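**Strategy**

Atom labels: ring C1 (CMe2), C2 (CHBr), C3 (CH2), C4 (CHCl), C5 (alkylidene carbon), C6 (CHCl); side chain C7 (=CH) and C8 (CH2Br). Everything rests on cutting the one cyclohexane ring at C2–C3. The key step exploits the 1,3-relationship of the C2 and C4 heteroatoms across C3, with C4 allylic to the exocyclic C5=C7 bond: a Lewis-acid-triggered aldehyde–diene closure forms C2–C3, the ring, the C2–O stereocentre and the C4–Cl stereocentre at once. Its precursor is an open-chain aldehyde (C2) with the C6 chloride already in place, a Z-configured C3=C4–C5=C7 diene and a silyl ether at C8; C2–OH is later exchanged for bromine with inversion.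

Key step: step 8

Remark: the hydroxypivalonitrile building block (source of C1, C2 and C6) is assumed to be purchasable; C2 is carried as a nitrile and C8 as a tert-butyldiphenylsilyl ether, a weaker donor towards TiCl4 than smaller silyl ethers.

**Route**

Step 1
Reactants: 1 propargyl alcohol; 2 vinyl bromide
Product: 3 pent-4-en-2-yn-1-ol
Conditions: PdCl2(PPh3)2 (2 mol%), CuI (4 mol%), Et2NH, THF, 0 °C to rt
Reagents that add atoms: none
Why: Sonogashira coupling (zerovalent palladium with CuI) joins the terminal alkyne carbon to the vinyl carbon under mild amine conditions that leave the free hydroxyl untouched, and no stereocentre is formed.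

Step 2
Reactants: 3 pent-4-en-2-yn-1-ol
Product: 5 (2Z)-3-iodopenta-2,4-dien-1-ol, via cyclic alkenylalanate 4 (not isolated)
Conditions: NaAlH2(OCH2CH2OMe)2, THF, 0 °C to rt; then I2, THF, –78 °C to 0 °C
Reagents that add atoms: iodine, SMILES II
Why: Hydroxyl-directed trans-hydroalumination of the propargylic alcohol places hydride on the carbon next to CH2O (C7) and aluminium on C5 in a five-membered chelate, and iodinolysis of the C–Al bond with retention gives the iodide cis to C8, which is the origin of the Z geometry (C6 cis to C8).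

Step 3
Reactants: 5 (2Z)-3-iodopenta-2,4-dien-1-ol
Product: 6 tert-butyl{[(2Z)-3-iodopenta-2,4-dien-1-yl]oxy}diphenylsilane
Conditions: TBDPSCl, imidazole, CH2Cl2, 0 °C to rt
Reagents that add atoms: tert-butyl(chloro)diphenylsilane, SMILES CC(C)(C)[Si](Cl)(c1ccccc1)c1ccccc1
Why: Standard silylation of a primary alcohol with a chlorosilane and imidazole gives a bulky silyl ether that is stable to the later steps and binds TiCl4 poorly, so the allylic C8–O bond should not ionise in step 8.

Step 4
Reactants: 7 3-hydroxy-2,2-dimethylpropanenitrile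
Product: 8 2,2-dimethyl-3-oxopropanenitrile
Conditions: (COCl)2, DMSO, CH2Cl2, –78 °C; then Et3N, –78 °C to 0 °C
Reagents that add atoms: none
Why: Swern oxidation stops cleanly at the aldehyde, which has no α-hydrogen and therefore cannot enolise or condense with itself.

Step 5
Reactants: 6 tert-butyl{[(2Z)-3-iodopenta-2,4-dien-1-yl]oxy}diphenylsilane; 8 2,2-dimethyl-3-oxopropanenitrile
Product: 10 (3R,4Z)-6-[(tert-butyldiphenylsilyl)oxy]-4-ethenyl-3-hydroxy-2,2-dimethylhex-4-enenitrile, via trimethylsilyl ether 9 (not isolated)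
Conditions: CrCl2 (10 mol%), N-[2-(4-isopropyl-4,5-dihydrooxazol-2-yl)-6-methylphenyl]methanesulfonamide (enantiomer that gives the 3R carbinol, 12 mol%), 1,8-bis(dimethylamino)naphthalene (12 mol%), NiCl2·(2,9-dimethyl-1,10-phenanthroline) (2 mol%), Mn powder, TMSCl, LiCl, MeCN, rt; then aq. citric acid, THF, 0 °C
Reagents that add atoms: none
Why: Catalytic asymmetric Nozaki–Hiyama–Kishi coupling, in which zerovalent nickel inserts into the C–I bond with retention of geometry, the alkenyl group passes to chromium and the sulfonamide-bound alkenylchromium adds to one face of the non-enolisable aldehyde, so that the ligand sets the C6 carbinol (3R) while nitrile and silyl ether are tolerated, TMSCl releases the product from chromium and Mn regenerates divalent chromium.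

Step 6
Reactants: 10 (3R,4Z)-6-[(tert-butyldiphenylsilyl)oxy]-4-ethenyl-3-hydroxy-2,2-dimethylhex-4-enenitrile
Product: 11 (3S,4Z)-6-[(tert-butyldiphenylsilyl)oxy]-3-chloro-4-ethenyl-2,2-dimethylhex-4-enenitrile
Conditions: PPh3, Cl3CC(O)CCl3, CH2Cl2, 0 °C
Reagents that add atoms: hexachloroacetone, SMILES ClC(Cl)(Cl)C(=O)C(Cl)(Cl)Cl
Why: Appel-type deoxychlorination with PPh3 and hexachloroacetone, a combination that converts secondary allylic alcohols into the unrearranged chlorides by SN2 displacement on the alkoxyphosphonium ion, should invert C6 from 3R to 3S, the SN2' terminus C7 being substituted and the β-nitrile disfavouring ionisation.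

Step 7
Reactants: 11 (3S,4Z)-6-[(tert-butyldiphenylsilyl)oxy]-3-chloro-4-ethenyl-2,2-dimethylhex-4-enenitrile
Product: 13 (3S,4Z)-6-[(tert-butyldiphenylsilyl)oxy]-3-chloro-4-ethenyl-2,2-dimethylhex-4-enal, via N-aluminated aldimine 12 (not isolated)
Conditions: i-Bu2AlH, CH2Cl2, –78 °C; then 1 M aq. HCl, 0 °C
Reagents that add atoms: water, SMILES O
Why: Partial reduction of a nitrile, in which i-Bu2AlH adds once and stops at the N-aluminated aldimine that aqueous acid hydrolyses to the aldehyde, and because C1 is quaternary neither over-reduction nor epimerisation nor loss of HCl can follow.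

Step 8
Reactants: 13 (3S,4Z)-6-[(tert-butyldiphenylsilyl)oxy]-3-chloro-4-ethenyl-2,2-dimethylhex-4-enal
Product: 15 (1R,3R,5S)-4-[(2Z)-2-[(tert-butyldiphenylsilyl)oxy]ethylidene]-3,5-dichloro-2,2-dimethylcyclohexan-1-ol, via trichlorotitanium alkoxide 14 (not isolated)
Conditions: TiCl4 (1.1 equiv), CH2Cl2, –78 °C; then sat. aq. NaHCO3
Reagents that add atoms: titanium tetrachloride, SMILES Cl[Ti](Cl)(Cl)Cl
Why: TiCl4 binds the non-enolisable aldehyde, the terminal carbon C3 of the s-trans diene attacks C2 to leave an allyl cation over C4, C5 and C7, and a chloride of the resulting titanate is passed to C4 through a six-membered array, the closest known reaction being the TiCl4 halo-Prins carbocyclization of olefinic aldehydes to 3-chlorocyclohexanols. The single ring closes in a 6-endo-trig mode with respect to the C3=C4 bond through a chair-like transition state. The existing C6 chlorine should stand pseudoaxial, because a pseudoequatorial chlorine would suffer allylic 1,3-strain with the C8 methylene of the Z-alkylidene, and this fixes the half-chair. C4 is set by axial, chair-like chloride delivery on the face of that half-chair that also carries the C6 chlorine, and C2 is set by the pseudoaxial position that the titanium-bound oxygen must take for this internal transfer, so that O at C2 and Cl at C4 and C6 should all be cis (if C–C bond formation is reversible, only the zwitterion with axial oxygen collapses quickly). The step needs capture at C4 and not at C7, retention of the C5=C7 geometry and survival of the C6–Cl and C8–O bonds: the titanium-bound chloride cannot reach the exocyclic C7, the C5–C7 bond keeps partial double-bond character throughout, and the aldehyde takes up the single equivalent of Lewis acid while the bulky silyl ether binds it poorly, so the allylic C–Cl and C–O bonds should stay un-ionised at –78 °C.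

Step 9
Reactants: 15 (1R,3R,5S)-4-[(2Z)-2-[(tert-butyldiphenylsilyl)oxy]ethylidene]-3,5-dichloro-2,2-dimethylcyclohexan-1-ol
Product: 16 (1R,3R,5S)-3,5-dichloro-4-[(2Z)-2-hydroxyethylidene]-2,2-dimethylcyclohexan-1-ol
Conditions: HF·pyridine, pyridine, THF, 0 °C to rt
Reagents that add atoms: none
Why: Fluoride-mediated desilylation under acidic, non-basic conditions cleaves the primary Si–O bond without the basicity of naked fluoride, so the two allylic chlorides (one with an antiperiplanar hydrogen) should not be eliminated.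

Step 10
Reactants: 16 (1R,3R,5S)-3,5-dichloro-4-[(2Z)-2-hydroxyethylidene]-2,2-dimethylcyclohexan-1-ol
Product: 18 (1S,3S,5S)-1-bromo-4-[(2Z)-2-bromoethylidene]-3,5-dichloro-2,2-dimethylcyclohexane, via allylic monobromide 17 (not isolated)
Conditions: CBr4 (excess), P(n-C8H17)3 (added slowly), toluene, 0 °C, then 70 °C
Reagents that add atoms: tetrabromomethane, SMILES BrC(Br)(Br)Br
Why: Appel bromination, in which the primary allylic alcohol at C8 reacts at 0 °C by SN2 (the SN2' site C5 is fully substituted) and, on heating, bromide displaces the C2 oxyphosphonium group with inversion from the face opposite both chlorines, the small and strongly nucleophilic trialkylphosphine being suited to hindered secondary carbinols and the excess of CBr4 keeping free phosphine away from the allylic bromide.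

**Compound list**

1 | propargyl alcohol (prop-2-yn-1-ol) | C#CCO | starting material
2 | vinyl bromide (bromoethene) | C=CBr | starting material
3 | pent-4-en-2-yn-1-ol | C=CC#CCO | intermediate
4 | sodium 3-ethenyl-2,2-bis(2-methoxyethoxy)-2,5-dihydro-1,2-oxaaluminol-2-uide (cyclic alkenylalanate, Al on the vinyl-bearing carbon) | [Na+].COCCO[Al-]1(OCCOC)OCC=C1C=C | intermediate
5 | (2Z)-3-iodopenta-2,4-dien-1-ol | OC/C=C(\I)C=C | intermediate
6 | tert-butyl{[(2Z)-3-iodopenta-2,4-dien-1-yl]oxy}diphenylsilane | C=C/C(I)=C/CO[Si](c1ccccc1)(c1ccccc1)C(C)(C)C | intermediate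
7 | 3-hydroxy-2,2-dimethylpropanenitrile | N#CC(C)(C)CO | starting material
8 | 2,2-dimethyl-3-oxopropanenitrile | N#CC(C)(C)C=O | intermediate
9 | (3R,4Z)-6-[(tert-butyldiphenylsilyl)oxy]-4-ethenyl-2,2-dimethyl-3-[(trimethylsilyl)oxy]hex-4-enenitrile | N#CC(C)(C)[C@H](O[Si](C)(C)C)/C(C=C)=C\CO[Si](c1ccccc1)(c1ccccc1)C(C)(C)C | intermediate
10 | (3R,4Z)-6-[(tert-butyldiphenylsilyl)oxy]-4-ethenyl-3-hydroxy-2,2-dimethylhex-4-enenitrile | N#CC(C)(C)[C@H](O)/C(C=C)=C\CO[Si](c1ccccc1)(c1ccccc1)C(C)(C)C | intermediate
11 | (3S,4Z)-6-[(tert-butyldiphenylsilyl)oxy]-3-chloro-4-ethenyl-2,2-dimethylhex-4-enenitrile | N#CC(C)(C)[C@@H](Cl)/C(C=C)=C\CO[Si](c1ccccc1)(c1ccccc1)C(C)(C)C | intermediate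
12 | N-(diisobutylalumanyl)imine of aldehyde 13 (N-aluminated aldimine, 3S,4Z) | CC(C)C[Al](CC(C)C)N=CC(C)(C)[C@@H](Cl)/C(C=C)=C\CO[Si](c1ccccc1)(c1ccccc1)C(C)(C)C | intermediate
13 | (3S,4Z)-6-[(tert-butyldiphenylsilyl)oxy]-3-chloro-4-ethenyl-2,2-dimethylhex-4-enal | O=CC(C)(C)[C@@H](Cl)/C(C=C)=C\CO[Si](c1ccccc1)(c1ccccc1)C(C)(C)C | intermediate
14 | trichlorotitanium alkoxide of cyclohexanol 15 | CC1(C)[C@H](O[Ti](Cl)(Cl)Cl)C[C@H](Cl)/C(=C/CO[Si](c2ccccc2)(c2ccccc2)C(C)(C)C)[C@@H]1Cl | intermediate
15 | (1R,3R,5S)-4-[(2Z)-2-[(tert-butyldiphenylsilyl)oxy]ethylidene]-3,5-dichloro-2,2-dimethylcyclohexan-1-ol (OH cis to both chlorines) | CC1(C)[C@H](O)C[C@H](Cl)/C(=C/CO[Si](c2ccccc2)(c2ccccc2)C(C)(C)C)[C@@H]1Cl | intermediate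
16 | (1R,3R,5S)-3,5-dichloro-4-[(2Z)-2-hydroxyethylidene]-2,2-dimethylcyclohexan-1-ol | CC1(C)[C@H](O)C[C@H](Cl)/C(=C/CO)[C@@H]1Cl | intermediate
17 | (1R,3R,5S)-4-[(2Z)-2-bromoethylidene]-3,5-dichloro-2,2-dimethylcyclohexan-1-ol | CC1(C)[C@H](O)C[C@H](Cl)/C(=C/CBr)[C@@H]1Cl | intermediate
18 | (1S,3S,5S)-1-bromo-4-[(2Z)-2-bromoethylidene]-3,5-dichloro-2,2-dimethylcyclohexane | CC1(C)[C@@H](Br)C[C@H](Cl)/C(=C/CBr)[C@@H]1Cl | target

**Step count and risk**

Total step count: 10. Longest linear sequence: 9 steps (steps 1, 2, 3, 5, 6, 7, 8, 9, 10); step 4 is a one-step branch.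

Steps most likely to fail:

Step 8. What may go wrong: closure through the competing chair in which the titanium-bound oxygen is equatorial, with chloride then arriving from outside, which would mean poor facial selectivity at C2. The C4/C6 relationship should hold in either chair. The fallback sets out from 13 and returns at 15. The cyclization is run as in step 8 and the product is taken on whatever its C2 configuration, including the C2-epimeric cyclohexanol F1. Oxidation with Dess–Martin periodinane (NaHCO3, CH2Cl2, 0 °C) should give the cyclohexanone F2, used crude to avoid loss of HCl. Reduction with LiBH(s-Bu)3 (THF, –78 °C) should then give 15, because the axial approach to C2 is closed by the two axial chlorines on C4 and C6, so hydride enters equatorially and leaves the hydroxyl axial and cis to both.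

Step 10. What may go wrong: retarded backside attack at the neopentyl C2 oxyphosphonium salt, so that elimination towards C3, a 1,2-methyl shift from C1 or quaternisation of the phosphine by the C8 bromide takes over. The fallback sets out from 15 and returns at 18. The C2 hydroxyl is converted into the chloromethanesulfonate F3 (ClCH2SO2Cl, pyridine, CH2Cl2, 0 °C). Displacement with Bu4NBr (toluene, 60 °C) should give, with inversion, the bromide silyl ether F4. HF·pyridine then frees the allylic alcohol F5, and CBr4/PPh3 (CH2Cl2, 0 °C) converts it into 18. The hard secondary substitution is thus done before the sensitive allylic bromide exists.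

Step 6. What may go wrong: chloride entering at C7 with allylic transposition, or ion-pair return that erodes the C6 configuration. The fallback sets out from 10 and returns at 13; it replaces the phosphonium activation by a tethered sulfate. i-Bu2AlH (CH2Cl2, –78 °C; aq. HCl) should give the hydroxy aldehyde F6, and NaBH4 (MeOH, 0 °C) the 1,3-diol F7. SO2Cl2/Et3N (CH2Cl2, –78 °C) should close the six-membered cyclic sulfate F8. LiCl (DMF, rt) should open it at the allylic C6 with inversion, the primary neopentyl C2 end being inert to SN2, to give the sulfate monoester F9. Hydrolysis (cat. H2SO4, H2O, THF) should give the chloro alcohol F10, and Dess–Martin oxidation (CH2Cl2, 0 °C) leads back to 13.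

**Further compounds**

F1 | step 8 | (1S,3R,5S)-4-[(2Z)-2-[(tert-butyldiphenylsilyl)oxy]ethylidene]-3,5-dichloro-2,2-dimethylcyclohexan-1-ol | CC1(C)[C@@H](O)C[C@H](Cl)/C(=C/CO[Si](c2ccccc2)(c2ccccc2)C(C)(C)C)[C@@H]1Cl
F2 | step 8 | (3R,5S)-4-[(2Z)-2-[(tert-butyldiphenylsilyl)oxy]ethylidene]-3,5-dichloro-2,2-dimethylcyclohexan-1-one | CC1(C)C(=O)C[C@H](Cl)/C(=C/CO[Si](c2ccccc2)(c2ccccc2)C(C)(C)C)[C@@H]1Cl
F3 | step 10 | (1R,3R,5S)-4-[(2Z)-2-[(tert-butyldiphenylsilyl)oxy]ethylidene]-3,5-dichloro-2,2-dimethylcyclohexyl chloromethanesulfonate | CC1(C)[C@H](OS(=O)(=O)CCl)C[C@H](Cl)/C(=C/CO[Si](c2ccccc2)(c2ccccc2)C(C)(C)C)[C@@H]1Cl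
F4 | step 10 | {(2Z)-2-[(2S,4S,6S)-4-bromo-2,6-dichloro-3,3-dimethylcyclohexylidene]ethoxy}(tert-butyl)diphenylsilane | CC1(C)[C@@H](Br)C[C@H](Cl)/C(=C/CO[Si](c2ccccc2)(c2ccccc2)C(C)(C)C)[C@@H]1Cl
F5 | step 10 | (2Z)-2-[(2S,4S,6S)-4-bromo-2,6-dichloro-3,3-dimethylcyclohexylidene]ethan-1-ol | CC1(C)[C@@H](Br)C[C@H](Cl)/C(=C/CO)[C@@H]1Cl
F6 | step 6 | (3R,4Z)-6-[(tert-butyldiphenylsilyl)oxy]-4-ethenyl-3-hydroxy-2,2-dimethylhex-4-enal | O=CC(C)(C)[C@H](O)/C(C=C)=C\CO[Si](c1ccccc1)(c1ccccc1)C(C)(C)C
F7 | step 6 | (3R,4Z)-6-[(tert-butyldiphenylsilyl)oxy]-4-ethenyl-2,2-dimethylhex-4-ene-1,3-diol | OCC(C)(C)[C@H](O)/C(C=C)=C\CO[Si](c1ccccc1)(c1ccccc1)C(C)(C)C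
F8 | step 6 | (4R)-4-[(3Z)-5-[(tert-butyldiphenylsilyl)oxy]penta-1,3-dien-3-yl]-5,5-dimethyl-1,3,2-dioxathiane 2,2-dioxide | CC1(C)COS(=O)(=O)O[C@@H]1/C(C=C)=C\CO[Si](c2ccccc2)(c2ccccc2)C(C)(C)C
F9 | step 6 | lithium (3S,4Z)-6-[(tert-butyldiphenylsilyl)oxy]-3-chloro-4-ethenyl-2,2-dimethylhex-4-en-1-yl sulfate | [Li+].[O-]S(=O)(=O)OCC(C)(C)[C@@H](Cl)/C(C=C)=C\CO[Si](c1ccccc1)(c1ccccc1)C(C)(C)C
F10 | step 6 | (3S,4Z)-6-[(tert-butyldiphenylsilyl)oxy]-3-chloro-4-ethenyl-2,2-dimethylhex-4-en-1-ol | OCC(C)(C)[C@@H](Cl)/C(C=C)=C\CO[Si](c1ccccc1)(c1ccccc1)C(C)(C)C
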